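**Retrosynthetic overview**
1. Benzopyran ring (made last): the O1–C2 bond comes from a p-quinone-methide-type benzylic cation captured by the chalcone 2'-oxygen. The cation is released by opening an all-cis 2,4,6-trisubstituted tetrahydropyran at its benzylic C–O bond (ring switch).
2. Tetrahydropyran (made first, a relay ring absent from the target): Prins cyclisation of an (R)-homoallylic alcohol with 4-acetoxybenzaldehyde, ended by Friedel–Crafts attack of the intact chalcone (C3') on the ring cation. This joins chalcone and diarylheptanoid and passes the carbinol configuration on to the future C4.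
3. The chalcone comes from a Claisen–Schmidt condensation; the homoallylic alcohol from an asymmetric allylboration, the only source of absolute configuration.
4. Ring order: tetrahydropyran, then benzopyran; C2 is fixed last, under thermodynamic control (2,4-trans).

Assumption: chalcone numbering is used for the acylphloroglucinol ring (ring A, primed locants, C1' bears the carbonyl; ring B is the cinnamoyl aryl ring), and the target is read as (2R,4S)-chroman with an (R)-carbinol in the side chain.

**Step 1**
Reactants: 1 2',4'-dihydroxy-6'-methoxyacetophenone; 2 4-hydroxybenzaldehyde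
Product: 3 helichrysetin
Conditions: KOH (50% aq., 20 equiv), EtOH, 25 °C, 48 h; then HCl (2 M) to pH 3
Reagents that add atoms: none
Why: Claisen–Schmidt (crossed aldol) condensation of the methyl ketone enolate with the non-enolisable aldehyde, where E1cB dehydration gives only the conjugated (E)-enone and no stereocentre is formed.

**Step 2**
Reactants: 4 3-(4-hydroxyphenyl)propanal
Product: 6 (R)-1-(4-hydroxyphenyl)hex-5-en-3-ol, via bis-borinate 5 (not isolated)
Conditions: (−)-Ipc2B(allyl) (2.2 equiv, 1 M in pentane), Et2O, −78 °C; then NaOH (3 M), H2O2 (30%), 0 → 25 °C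
Reagents that add atoms: (−)-B-allyldiisopinocampheylborane [from (+)-α-pinene], C=CCB([C@@H]1C[C@@H]2C[C@H]([C@H]1C)C2(C)C)[C@@H]1C[C@@H]2C[C@H]([C@H]1C)C2(C)C
Why: Brown asymmetric allylboration through a chair Zimmerman–Traxler transition state delivers allyl to the Si face of the aldehyde, which here (allyl outranks the arylethyl chain) is the (R)-carbinol; the first equivalent of borane is consumed by the phenol as an aryl borinate that the oxidative work-up cleaves.

**Step 3**
Reactants: 6 (R)-1-(4-hydroxyphenyl)hex-5-en-3-ol; 7 4-acetoxybenzaldehyde; 3 helichrysetin (1.5 equiv)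
Product: 9 3'-[(2R,4S,6R)-2-(4-hydroxyphenyl)-6-[2-(4-hydroxyphenyl)ethyl]oxan-4-yl]helichrysetin, via aryl acetate tetrahydropyran 8 (not isolated)
Conditions: BF3·OEt2 (2.5 equiv), CH2Cl2–Et2O (4:1), −40 → −10 °C; then NH3 (7 M in MeOH), 0 °C, 30 min
Reagents that add atoms: none
Why: Prins cyclisation with Friedel–Crafts termination, in which the (E)-oxocarbenium ion from 6 and 7 closes through a chair with both substituents equatorial and the oxan-4-yl cation is captured equatorially by C3' of 3 (between the two free hydroxyls, the most electron-rich and least hindered carbon), so the (R)-carbinol sets the all-cis (2R,4S,6R) ring; the electron-poor 4-acetoxyphenyl group suppresses 2-oxonia-Cope scrambling and is unmasked by the ammonia quench.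

**Step 4**
Reactants: 9 all-cis tetrahydropyran chalcone
Product: 10 tetrakis-O-TIPS ether of 9 (2'-OH free)
Conditions: TIPSCl (6 equiv), imidazole (12 equiv), DMAP (0.1 equiv), DMF, 40 °C
Reagents that add atoms: chlorotriisopropylsilane (TIPSCl), CC(C)[Si](Cl)(C(C)C)C(C)C
Why: Silyl ether formation with R3SiCl/imidazole takes the four non-chelated phenols and leaves the 2'-OH (hydrogen-bonded to the ketone and flanked on both sides) free, which marks it as the only oxygen able to close the benzopyran; no stereocentre is touched.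

**Step 5**
Reactants: 10 tetrakis-O-TIPS tetrahydropyran chalcone
Product: 13 target chroman chalcone (2R,4S; side chain 2R), via 2'-O-trimethylsilyl ether 11 (not isolated), via silylated chroman 12 (not isolated)
Conditions: TMSOTf (1.3 equiv), 2,6-lutidine (1.0 equiv), CH2Cl2, −78 → 0 °C; then TBAF/AcOH (1:1, 8 equiv), THF, 0 °C
Reagents that add atoms: none
Why: Proposed new method: silyl-relayed ring switch through a p-quinone-methide-type benzylic cation – TMSOTf/2,6-lutidine silylates the 2'-OH, the remaining TMSOTf silylates the tetrahydropyran oxygen, the benzylic C–O bond ionises with help from the 4-silyloxyphenyl group, the side-chain oxygen leaves as its TMS ether and the 2'-O-TMS oxygen closes the six-membered benzopyran and passes the silyl cation on; the driving force is the move of silicon from an acylphenol oxygen to an alkoxide oxygen (no chelated OH is given up), the hindered 4'-O-TIPS oxygen cannot compete, C2 equilibrates by reversible ionisation to the 2,4-trans (2R) isomer (aryl equatorial, C4 chain pseudo-axial beside the peri 5-silyloxy group), and C4 and the carbinol are untouched; the closest known reaction types are the acid-promoted epimerisation or isomerisation of 2-aryltetrahydropyrans through ring-opened benzylic cations and the TMSOTf-catalysed alkylation of silyl ethers by stabilised cations; buffered fluoride then removes all silyl groups.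

**Compound list**
1 | 1-(2,4-dihydroxy-6-methoxyphenyl)ethan-1-one (2',4'-dihydroxy-6'-methoxyacetophenone) | CC(=O)c1c(O)cc(O)cc1OC | starting material
2 | 4-hydroxybenzaldehyde | O=Cc1ccc(O)cc1 | starting material
3 | helichrysetin, (E)-1-(2,4-dihydroxy-6-methoxyphenyl)-3-(4-hydroxyphenyl)prop-2-en-1-one | COc1cc(O)cc(O)c1C(=O)/C=C/c1ccc(O)cc1 | intermediate
4 | 3-(4-hydroxyphenyl)propanal | O=CCCc1ccc(O)cc1 | starting material
5 | bis(diisopinocampheylboryl) derivative of 6 (boron on the carbinol oxygen and on the phenol oxygen; carbinol R) | C=CC[C@H](OB([C@@H]3C[C@@H]4C[C@H]([C@H]3C)C4(C)C)[C@@H]3C[C@@H]4C[C@H]([C@H]3C)C4(C)C)CCc1ccc(OB([C@@H]3C[C@@H]4C[C@H]([C@H]3C)C4(C)C)[C@@H]3C[C@@H]4C[C@H]([C@H]3C)C4(C)C)cc1 | intermediate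
6 | (R)-1-(4-hydroxyphenyl)hex-5-en-3-ol, i.e. 4-[(3R)-3-hydroxyhex-5-en-1-yl]phenol | C=CC[C@H](O)CCc1ccc(O)cc1 | intermediate
7 | 4-formylphenyl acetate (4-acetoxybenzaldehyde) | CC(=O)Oc1ccc(C=O)cc1 | starting material
8 | 4-[(2R,4S,6R)-4-{2,6-dihydroxy-3-[(E)-3-(4-hydroxyphenyl)prop-2-enoyl]-4-methoxyphenyl}-6-[2-(4-hydroxyphenyl)ethyl]oxan-2-yl]phenyl acetate (all-cis) | O1[C@@H](c2ccc(OC(C)=O)cc2)C[C@@H](c2c(O)c(C(=O)/C=C/c3ccc(O)cc3)c(OC)cc2O)C[C@H]1CCc1ccc(O)cc1 | intermediate
9 | (E)-1-{2,4-dihydroxy-3-[(2R,4S,6R)-2-(4-hydroxyphenyl)-6-[2-(4-hydroxyphenyl)ethyl]oxan-4-yl]-6-methoxyphenyl}-3-(4-hydroxyphenyl)prop-2-en-1-one (all-cis tetrahydropyran on C3' of helichrysetin) | O1[C@@H](c2ccc(O)cc2)C[C@@H](c2c(O)c(C(=O)/C=C/c3ccc(O)cc3)c(OC)cc2O)C[C@H]1CCc1ccc(O)cc1 | intermediate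
10 | tetrakis(triisopropylsilyl) ether of 9: TIPS on the 4'-oxygen, the ring B oxygen and both 4-hydroxyphenyl oxygens; 2'-OH free; all-cis (2R,4S,6R) ring | O1[C@@H](c2ccc(O[Si](C(C)C)(C(C)C)C(C)C)cc2)C[C@@H](c2c(O)c(C(=O)/C=C/c3ccc(O[Si](C(C)C)(C(C)C)C(C)C)cc3)c(OC)cc2O[Si](C(C)C)(C(C)C)C(C)C)C[C@H]1CCc1ccc(O[Si](C(C)C)(C(C)C)C(C)C)cc1 | intermediate
11 | 2'-O-trimethylsilyl ether of 10 | O1[C@@H](c2ccc(O[Si](C(C)C)(C(C)C)C(C)C)cc2)C[C@@H](c2c(O[Si](C)(C)C)c(C(=O)/C=C/c3ccc(O[Si](C(C)C)(C(C)C)C(C)C)cc3)c(OC)cc2O[Si](C(C)C)(C(C)C)C(C)C)C[C@H]1CCc1ccc(O[Si](C(C)C)(C(C)C)C(C)C)cc1 | intermediate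
12 | 13 carrying TIPS on its four phenolic oxygens and TMS on the side-chain carbinol oxygen (same spatial arrangement at the three stereocentres as 13) | COc1cc(O[Si](C(C)C)(C(C)C)C(C)C)c2c(c1C(=O)/C=C/c1ccc(O[Si](C(C)C)(C(C)C)C(C)C)cc1)O[C@@H](c1ccc(O[Si](C(C)C)(C(C)C)C(C)C)cc1)C[C@@H]2C[C@H](O[Si](C)(C)C)CCc1ccc(O[Si](C(C)C)(C(C)C)C(C)C)cc1 | intermediate
13 | (E)-1-[(2R,4S)-5-hydroxy-4-[(2R)-2-hydroxy-4-(4-hydroxyphenyl)butyl]-2-(4-hydroxyphenyl)-7-methoxy-3,4-dihydro-2H-chromen-8-yl]-3-(4-hydroxyphenyl)prop-2-en-1-one (2,4-trans) | COc1cc(O)c2c(c1C(=O)/C=C/c1ccc(O)cc1)O[C@@H](c1ccc(O)cc1)C[C@@H]2C[C@H](O)CCc1ccc(O)cc1 | target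

**Step count and risks**
Total steps: 5. Longest linear sequence: 4 (steps 2, 3, 4, 5, or steps 1, 3, 4, 5).

The step most likely to fail is step 5. The silyl relay is untested: the switch may stop at an equilibrium mixture, the 2'-O-TMS oxygen may add reversibly to the silyl-activated enone (flavanone-type closure), and some C2 epimer will form. The fallback replaces the reversible silyl relay by an irreversible acetyl relay; it sets out from 10 and comes back at 13. After silylation of the 2'-OH as before (giving 11), Ac2O (3 equiv) is added to the TMSOTf-containing solution at −40 → 0 °C. The tetrahydropyran oxygen is acetylated, the ring opens to the same benzylic cation, and the side-chain oxygen is now an ester that cannot re-close. The 2'-O-TMS oxygen closes the benzopyran to give the side-chain acetate of the tetrakis-TIPS chroman F1. K2CO3/MeOH (phenols still silylated, so no p-phenoxide can open the ring) gives the tetrakis-TIPS chroman alcohol F2, and TBAF/AcOH gives 13.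

The second is step 3. The free chalcone is poorly soluble, the aldehyde can condense directly with ring A, and attack at C5' or a second alkylation is possible. The fallback changes the order of events; it sets out from 6 (with 7 and 1) and comes back at 9. The cheap, soluble acetophenone 1 (3 equiv) is used as the terminating arene under the same BF3·OEt2 conditions with an aqueous NaHCO3 work-up, giving the aryl acetate tetrahydropyran acetophenone F3. The chalcone is then built on the base-stable tetrahydropyran by Claisen–Schmidt condensation with 2 (KOH, EtOH, 25 °C), which also cleaves the acetate and gives 9; step 1 is then not needed.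

The third is step 1. Ketone and aldehyde are both phenoxides under KOH and the condensation may stall at low conversion. The fallback is a protecting-group route; it sets out from 1 and comes back at 3. MOMCl/iPr2NEt (CH2Cl2, 0 °C) protects only the non-chelated 4-OH to give the mono-MOM acetophenone F4. Condensation with purchased 4-(methoxymethoxy)benzaldehyde (KOH, EtOH) gives the bis-MOM chalcone F5, and HCl/MeOH (25 °C) gives 3.

**Further compounds**
F1 | step 5 | side-chain acetate of the tetrakis-TIPS chroman (12 with acetyl in place of TMS) | COc1cc(O[Si](C(C)C)(C(C)C)C(C)C)c2c(c1C(=O)/C=C/c1ccc(O[Si](C(C)C)(C(C)C)C(C)C)cc1)O[C@@H](c1ccc(O[Si](C(C)C)(C(C)C)C(C)C)cc1)C[C@@H]2C[C@H](OC(C)=O)CCc1ccc(O[Si](C(C)C)(C(C)C)C(C)C)cc1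
F2 | step 5 | tetrakis-TIPS ether of 13 at its four phenolic oxygens (side-chain OH free) | COc1cc(O[Si](C(C)C)(C(C)C)C(C)C)c2c(c1C(=O)/C=C/c1ccc(O[Si](C(C)C)(C(C)C)C(C)C)cc1)O[C@@H](c1ccc(O[Si](C(C)C)(C(C)C)C(C)C)cc1)C[C@@H]2C[C@H](O)CCc1ccc(O[Si](C(C)C)(C(C)C)C(C)C)cc1
F3 | step 3 | 4-[(2R,4S,6R)-4-(3-acetyl-2,6-dihydroxy-4-methoxyphenyl)-6-[2-(4-hydroxyphenyl)ethyl]oxan-2-yl]phenyl acetate (all-cis) | O1[C@@H](c2ccc(OC(C)=O)cc2)C[C@@H](c2c(O)c(C(C)=O)c(OC)cc2O)C[C@H]1CCc1ccc(O)cc1
F4 | step 1 | 1-[2-hydroxy-6-methoxy-4-(methoxymethoxy)phenyl]ethan-1-one | CC(=O)c1c(O)cc(OCOC)cc1OC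
F5 | step 1 | (E)-1-[2-hydroxy-6-methoxy-4-(methoxymethoxy)phenyl]-3-[4-(methoxymethoxy)phenyl]prop-2-en-1-one | COCOc1ccc(/C=C/C(=O)c2c(O)cc(OCOC)cc2OC)cc1
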